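**Retrosynthetic overview**

1. Target 19 ⇐ open-chain bromo enal 16 in one flask: the C6–C7 bond (the bond that closes farnesyl diphosphate to the germacrane ring) forms the ten-membered ring first, then the C6 alkoxide closes the 12,6-lactone on the C12 methyl ester. The free 8-OH is left unprotected to steer chromium.
2. 16 ⇐ epoxy dialdehyde 13: acrylate unit added at C7, 8,9-epoxide opened at C9 by acetate with inversion, SN2′ bromination.
3. 13 ⇐ dienol 10: Sharpless epoxidation sets C8 and C9; one oxidation gives both aldehydes.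
4. 10 ⇐ (Z)-vinyl iodide 8 + vinylstannane 9; 8 ⇐ nerol 1 (C1–C6, C15 and the 4Z alkene), an iodo-Wittig unit (C10, C14) and acid 7.

Assumption: nerol, (2R)-2-methylbutanoic acid and (2E)-3-(tributylstannyl)prop-2-en-1-ol are bought; locants C1–C15 in the comments are germacrane locants of 19 (C6 lactone O-carbon, C7 ring-fusion CH, C8 CHOH, C9 CHOAc, C10 alkene carbon bearing C14, C12 lactone carbonyl, C13 exocyclic methylene).

**Route**

Step 1
Reactants: 1 nerol, (2Z)-3,7-dimethylocta-2,6-dien-1-ol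
Product: 2 neryl triethylsilyl ether, triethyl{[(2Z)-3,7-dimethylocta-2,6-dien-1-yl]oxy}silane
Conditions: Et3SiCl, imidazole, CH2Cl2, 0 °C → rt
Reagents that add atoms: chlorotriethylsilane, CC[Si](Cl)(CC)CC
Why: Standard silylation of a primary allylic alcohol; the triethylsilyl group is chosen because step 8 converts it directly into the C6 aldehyde.

Step 2
Reactants: 2 neryl triethylsilyl ether
Product: 4 (4Z)-4-methyl-6-[(triethylsilyl)oxy]hex-4-enal, via ozonide 3 (not isolated)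
Conditions: O3 (1.0 equiv, Sudan Red 7B end point), CH2Cl2, −78 °C; then PPh3, −78 °C → rt
Reagents that add atoms: ozone, [O-][O+]=O
Why: Chemoselective ozonolysis cleaves the remote, more electron-rich isopropylidene alkene before the alkene deactivated by the allylic silyloxy group, and reductive work-up leaves the Z alkene untouched.

Step 3
Reactants: 4 (4Z)-4-methyl-6-[(triethylsilyl)oxy]hex-4-enal
Product: 5 ethyl (2Z,6Z)-2-iodo-6-methyl-8-[(triethylsilyl)oxy]octa-2,6-dienoate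
Conditions: Ph3P=CHCO2Et, NIS, CH2Cl2, −20 °C, 30 min; then 4, −20 °C → rt
Reagents that add atoms: ethyl (triphenylphosphoranylidene)acetate, CCOC(=O)C=P(c1ccccc1)(c1ccccc1)c1ccccc1; N-iodosuccinimide, O=C1CCC(=O)N1I
Why: Tandem ylide iodination–Wittig olefination; the stabilised iodo ylide places the chain trans to the ester, which fixes the 1(10) alkene geometry of the target (C14 trans, future C9 cis to the chain).

Step 4
Reactants: 5 ethyl (2Z,6Z)-2-iodo-6-methyl-8-[(triethylsilyl)oxy]octa-2,6-dienoate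
Product: 6 (2Z,6Z)-2-iodo-6-methyl-8-[(triethylsilyl)oxy]octa-2,6-dien-1-ol
Conditions: iBu2AlH (2.5 equiv), CH2Cl2, −78 °C; aq. KNaC4H4O6 (potassium sodium tartrate)
Reagents that add atoms: none
Why: 1,2-Reduction of the enoate by the aluminium hydride gives the C14 allylic alcohol; vinyl iodide and silyl ether are inert at −78 °C.

Step 5
Reactants: 6 (2Z,6Z)-2-iodo-6-methyl-8-[(triethylsilyl)oxy]octa-2,6-dien-1-ol; 7 (2R)-2-methylbutanoic acid
Product: 8 (2Z,6Z)-2-iodo-6-methyl-8-[(triethylsilyl)oxy]octa-2,6-dien-1-yl (2R)-2-methylbutanoate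
Conditions: DCC, DMAP (10 mol %), CH2Cl2, 0 °C → rt
Reagents that add atoms: none
Why: Steglich esterification of the only free hydroxyl; the α-branched aliphatic acid does not racemise under these conditions, so the (R) centre is carried in unchanged.

Step 6
Reactants: 8 (2Z,6Z)-2-iodo-6-methyl-8-[(triethylsilyl)oxy]octa-2,6-dien-1-yl (2R)-2-methylbutanoate; 9 (2E)-3-(tributylstannyl)prop-2-en-1-ol
Product: 10 (2E,6Z)-2-[(1E)-3-hydroxyprop-1-en-1-yl]-6-methyl-8-[(triethylsilyl)oxy]octa-2,6-dien-1-yl (2R)-2-methylbutanoate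
Conditions: CuTC [Cu(O2C-2-thienyl)] (1.5 equiv), NMP, 0 °C → rt
Reagents that add atoms: none
Why: Liebeskind's copper-carboxylate-mediated Stille-type coupling joins the two sp2 carbons (C9–C10) with retention of both alkene geometries and avoids zerovalent palladium, which could ionise the allylic ester.

Step 7
Reactants: 10 (2E,6Z)-2-[(1E)-3-hydroxyprop-1-en-1-yl]-6-methyl-8-[(triethylsilyl)oxy]octa-2,6-dien-1-yl (2R)-2-methylbutanoate
Product: 11 (2Z,6Z)-2-[(2S,3S)-3-(hydroxymethyl)oxiran-2-yl]-6-methyl-8-[(triethylsilyl)oxy]octa-2,6-dien-1-yl (2R)-2-methylbutanoate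
Conditions: Ti(OiPr)4 (10 mol %), L-(+)-diethyl tartrate (12 mol %), t-BuOOH, 4 Å MS, CH2Cl2, −20 °C
Reagents that add atoms: tert-butyl hydroperoxide, CC(C)(C)OO
Why: Sharpless asymmetric epoxidation of the only allylic alcohol; L-(+)-tartrate gives the (2S,3S)-epoxy alcohol from an (E)-allylic alcohol, which sets C8 (final) and C9 (to be inverted in step 10) by reagent control.

Step 8
Reactants: 11 (2Z,6Z)-2-[(2S,3S)-3-(hydroxymethyl)oxiran-2-yl]-6-methyl-8-[(triethylsilyl)oxy]octa-2,6-dien-1-yl (2R)-2-methylbutanoate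
Product: 13 (2Z,6Z)-2-[(2S,3R)-3-formyloxiran-2-yl]-6-methyl-8-oxoocta-2,6-dien-1-yl (2R)-2-methylbutanoate, via diol 12 (not isolated)
Conditions: IBX (5 equiv), wet DMSO, rt
Reagents that add atoms: none
Why: IBX in DMSO cleaves the primary triethylsilyl ether and oxidises both primary alcohols, so one operation gives the C6 (Z)-enal and the C7 epoxy aldehyde without acid, base or alkene isomerisation; the epoxide serves as the protecting group for O8.

Step 9
Reactants: 13 (2Z,6Z)-2-[(2S,3R)-3-formyloxiran-2-yl]-6-methyl-8-oxoocta-2,6-dien-1-yl (2R)-2-methylbutanoate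
Product: 14 methyl (3RS,4S,5S,6Z,10Z)-4,5-epoxy-3-hydroxy-10-methyl-2-methylidene-6-({[(2R)-2-methylbutanoyl]oxy}methyl)-12-oxododeca-6,10-dienoate
Conditions: methyl propiolate, iBu2AlH, NMO, THF, 0 °C, 1 h; then 13, −40 → 0 °C; aq. KNaC4H4O6
Reagents that add atoms: methyl propiolate, C#CC(=O)OC
Why: Vinylalumination (hydroalumination of the propiolate, then carbonyl addition) gives a Morita–Baylis–Hillman-type adduct without amine base; the α-oxygenated aldehyde reacts far faster than the β,β-disubstituted enal, and the new C7 carbinol is left as a mixture because it becomes sp2 in step 11.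

Step 10
Reactants: 14 methyl (3RS,4S,5S,6Z,10Z)-4,5-epoxy-3-hydroxy-10-methyl-2-methylidene-6-({[(2R)-2-methylbutanoyl]oxy}methyl)-12-oxododeca-6,10-dienoate
Product: 15 methyl (3RS,4S,5R,6Z,10Z)-5-acetoxy-3,4-dihydroxy-10-methyl-2-methylidene-6-({[(2R)-2-methylbutanoyl]oxy}methyl)-12-oxododeca-6,10-dienoate
Conditions: Ti(OiPr)4 (1.5 equiv), AcOH (2 equiv), CH2Cl2, rt; aq. tartaric acid
Reagents that add atoms: acetic acid, CC(=O)O
Why: Sharpless titanium-mediated opening of a 2,3-epoxy alcohol by a carboxylic acid; titanium bound to the C7 alkoxide delivers acetate to the distal, allylic epoxide carbon C9 with SN2 inversion, giving the 9-acetate (9R) and the free 8-hydroxyl (8S) already differentiated.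

Step 11
Reactants: 15 methyl (3RS,4S,5R,6Z,10Z)-5-acetoxy-3,4-dihydroxy-10-methyl-2-methylidene-6-({[(2R)-2-methylbutanoyl]oxy}methyl)-12-oxododeca-6,10-dienoate
Product: 16 methyl (2Z,4S,5R,6Z,10Z)-5-acetoxy-2-(bromomethyl)-4-hydroxy-10-methyl-6-({[(2R)-2-methylbutanoyl]oxy}methyl)-12-oxododeca-2,6,10-trienoate
Conditions: NBS, Me2S, CH2Cl2, −20 → 0 °C
Reagents that add atoms: N-bromosuccinimide, O=C1CCC(=O)N1Br
Why: Corey–Kim-type bromination is selective for the activated allylic alcohol over the saturated 8-hydroxyl and proceeds with SN2′ transposition to the thermodynamically preferred (Z)-2-(bromomethyl)enoate, which erases the C7 mixture.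

Step 12
Reactants: 16 methyl (2Z,4S,5R,6Z,10Z)-5-acetoxy-2-(bromomethyl)-4-hydroxy-10-methyl-6-({[(2R)-2-methylbutanoyl]oxy}methyl)-12-oxododeca-2,6,10-trienoate
Product: 19 [(3aR,4S,5R,6Z,10Z,11aR)-5-acetoxy-4-hydroxy-10-methyl-3-methylidene-2-oxo-2,3,3a,4,5,8,9,11a-octahydrocyclodeca[b]furan-6-yl]methyl (2R)-2-methylbutanoate, via allylchromium 17 (not isolated), via chromium alkoxide 18 (not isolated)
Conditions: CrCl2 (10 equiv), THF, rt, 16 added over 8 h by syringe pump (final 3 mM); then aq. NH4Cl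
Reagents that add atoms: none
Why: Intramolecular Nozaki–Hiyama (chromium Barbier) 2-(alkoxycarbonyl)allylation in which the free 8-hydroxyl binds chromium in a six-membered chelate across the Z-allyl unit, so the tethered enal is delivered to the C7 face syn to C9 (7R from 8S) while the ten-membered ring enforces the 6,7-anti arrangement (6R), and the resulting C6 chromium alkoxide then closes the γ-lactone on the methyl ester ahead of the neutral 8-hydroxyl.

**Compound list**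

1 | nerol, (2Z)-3,7-dimethylocta-2,6-dien-1-ol | OC/C=C(/C)CCC=C(C)C | starting material
2 | neryl triethylsilyl ether | CC[Si](CC)(CC)OC/C=C(/C)CCC=C(C)C | intermediate
3 | ozonide, 3-{(3Z)-3-methyl-5-[(triethylsilyl)oxy]pent-3-en-1-yl}-5,5-dimethyl-1,2,4-trioxolane | CC[Si](CC)(CC)OC/C=C(/C)CCC1OOC(C)(C)O1 | intermediate
4 | (4Z)-4-methyl-6-[(triethylsilyl)oxy]hex-4-enal | CC[Si](CC)(CC)OC/C=C(/C)CCC=O | intermediate
5 | ethyl (2Z,6Z)-2-iodo-6-methyl-8-[(triethylsilyl)oxy]octa-2,6-dienoate | CC[Si](CC)(CC)OC/C=C(/C)CC/C=C(\I)C(=O)OCC | intermediate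
6 | (2Z,6Z)-2-iodo-6-methyl-8-[(triethylsilyl)oxy]octa-2,6-dien-1-ol | CC[Si](CC)(CC)OC/C=C(/C)CC/C=C(\I)CO | intermediate
7 | (2R)-2-methylbutanoic acid | CC[C@@H](C)C(=O)O | starting material
8 | (2Z,6Z)-2-iodo-6-methyl-8-[(triethylsilyl)oxy]octa-2,6-dien-1-yl (2R)-2-methylbutanoate | CC[Si](CC)(CC)OC/C=C(/C)CC/C=C(\I)COC(=O)[C@H](C)CC | intermediate
9 | (2E)-3-(tributylstannyl)prop-2-en-1-ol | CCCC[Sn](CCCC)(CCCC)/C=C/CO | starting material
10 | (2E,6Z)-2-[(1E)-3-hydroxyprop-1-en-1-yl]-6-methyl-8-[(triethylsilyl)oxy]octa-2,6-dien-1-yl (2R)-2-methylbutanoate | CC[Si](CC)(CC)OC/C=C(/C)CC/C=C(/COC(=O)[C@H](C)CC)\C=C\CO | intermediate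
11 | (2Z,6Z)-2-[(2S,3S)-3-(hydroxymethyl)oxiran-2-yl]-6-methyl-8-[(triethylsilyl)oxy]octa-2,6-dien-1-yl (2R)-2-methylbutanoate | CC[Si](CC)(CC)OC/C=C(/C)CC/C=C(/COC(=O)[C@H](C)CC)[C@@H]1O[C@H]1CO | intermediate
12 | (2Z,6Z)-8-hydroxy-2-[(2S,3S)-3-(hydroxymethyl)oxiran-2-yl]-6-methylocta-2,6-dien-1-yl (2R)-2-methylbutanoate | OC/C=C(/C)CC/C=C(/COC(=O)[C@H](C)CC)[C@@H]1O[C@H]1CO | intermediate
13 | (2Z,6Z)-2-[(2S,3R)-3-formyloxiran-2-yl]-6-methyl-8-oxoocta-2,6-dien-1-yl (2R)-2-methylbutanoate | O=C/C=C(/C)CC/C=C(/COC(=O)[C@H](C)CC)[C@@H]1O[C@H]1C=O | intermediate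
14 | methyl (3RS,4S,5S,6Z,10Z)-4,5-epoxy-3-hydroxy-10-methyl-2-methylidene-6-({[(2R)-2-methylbutanoyl]oxy}methyl)-12-oxododeca-6,10-dienoate (C3 epimers) | O=C/C=C(/C)CC/C=C(/COC(=O)[C@H](C)CC)[C@@H]1O[C@H]1C(O)C(=C)C(=O)OC | intermediate
15 | methyl (3RS,4S,5R,6Z,10Z)-5-acetoxy-3,4-dihydroxy-10-methyl-2-methylidene-6-({[(2R)-2-methylbutanoyl]oxy}methyl)-12-oxododeca-6,10-dienoate (C3 epimers) | O=C/C=C(/C)CC/C=C(/COC(=O)[C@H](C)CC)[C@@H](OC(C)=O)[C@@H](O)C(O)C(=C)C(=O)OC | intermediate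
16 | methyl (2Z,4S,5R,6Z,10Z)-5-acetoxy-2-(bromomethyl)-4-hydroxy-10-methyl-6-({[(2R)-2-methylbutanoyl]oxy}methyl)-12-oxododeca-2,6,10-trienoate | O=C/C=C(/C)CC/C=C(/COC(=O)[C@H](C)CC)[C@@H](OC(C)=O)[C@@H](O)/C=C(\CBr)C(=O)OC | intermediate
17 | allylchromium dichloride of 16 (CrCl2 in place of Br at C13) | O=C/C=C(/C)CC/C=C(/COC(=O)[C@H](C)CC)[C@@H](OC(C)=O)[C@@H](O)/C=C(\C[Cr](Cl)Cl)C(=O)OC | intermediate
18 | ten-membered-ring seco-lactone methyl ester as its C6 dichlorochromium alkoxide (8-OH free, 9-OAc; C6, C7, C8, C9 as in 19) | C=C(C(=O)OC)[C@H]1[C@H](O[Cr](Cl)Cl)/C=C(/C)CC/C=C(/COC(=O)[C@H](C)CC)[C@@H](OC(C)=O)[C@H]1O | intermediate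
19 | [(3aR,4S,5R,6Z,10Z,11aR)-5-acetoxy-4-hydroxy-10-methyl-3-methylidene-2-oxo-2,3,3a,4,5,8,9,11a-octahydrocyclodeca[b]furan-6-yl]methyl (2R)-2-methylbutanoate (CNP0005248.2) | C=C1C(=O)O[C@@H]2/C=C(/C)CC/C=C(/COC(=O)[C@H](C)CC)[C@@H](OC(C)=O)[C@@H](O)[C@@H]12 | target

**Step count and risks**

Total step count: 12. Longest linear sequence: 12 steps (1 → 19); 7 and 9 are bought.

The three steps most likely to fail:

Step 12 (macrocyclisation). The risks are oligomerisation, the wrong C6/C7 diastereomer, and lactonisation through the 8-hydroxyl to the 12,8-lactone. The fallback sets out from 16: the 8-hydroxyl is capped with MOMCl and iPr2NEt to give the methoxymethyl ether bromide F13, whose ether oxygen can still bind chromium but cannot lactonise. CrCl2 closure under the same high dilution then gives only the 12,6-lactone, the methoxymethyl-protected lactone F14. ZnBr2 and n-PrSH in CH2Cl2 at 0 °C remove the acetal and the sequence comes back to the route at 19.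

Step 10 (acetolysis of the vinyl epoxide). The risks are attack at C1 (SN2′) or C8, participation of the C14 ester, and acetyl migration on titanium. The fallback sets out from 8 and drops the epoxide altogether. Nozaki–Hiyama–Kishi coupling (CrCl2, NiCl2 cat., DMSO) of 8 with bought (S)-glyceraldehyde acetonide F6 gives the Felkin (anti) allylic alcohol F7, which is acetylated (Ac2O, pyridine, DMAP) to the acetate F8. TFA–H2O at 0 °C removes acetonide and silyl ether to give the triol F9, and Et3SiOTf with 2,6-lutidine gives the tris(triethylsilyl) ether F10. Swern oxidation converts both primary silyl ethers into aldehydes (the silyl-protected dialdehyde F11), vinylalumination as in step 9 gives the silyl-protected allylic alcohol F12, and HF·pyridine frees the 8-hydroxyl, coming back to the route at 15.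

Step 9 (one of two aldehydes must react). The risks are addition to the enal as well and opening of the epoxide by the alane. The fallback sets out from 11 and keeps C6 masked. Dess–Martin periodinane with NaHCO3 oxidises only the free alcohol to the silyl-protected epoxy aldehyde F1, so the vinylalane meets a single aldehyde and gives the epoxy allylic alcohol F2. Ti(OiPr)4 and AcOH then give the acetoxy diol F3, and NBS with Me2S gives the silyl-protected bromide F4. HF·pyridine gives the allylic alcohol F5, and MnO2 in CH2Cl2 oxidises only that allylic alcohol, coming back to the route at 16.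

**Further compounds**

F1 | step 9 | (2Z,6Z)-2-[(2S,3R)-3-formyloxiran-2-yl]-6-methyl-8-[(triethylsilyl)oxy]octa-2,6-dien-1-yl (2R)-2-methylbutanoate | CC[Si](CC)(CC)OC/C=C(/C)CC/C=C(/COC(=O)[C@H](C)CC)[C@@H]1O[C@H]1C=O
F2 | step 9 | methyl (3RS,4S,5S,6Z,10Z)-4,5-epoxy-3-hydroxy-10-methyl-2-methylidene-6-({[(2R)-2-methylbutanoyl]oxy}methyl)-12-[(triethylsilyl)oxy]dodeca-6,10-dienoate | CC[Si](CC)(CC)OC/C=C(/C)CC/C=C(/COC(=O)[C@H](C)CC)[C@@H]1O[C@H]1C(O)C(=C)C(=O)OC
F3 | step 9 | methyl (3RS,4S,5R,6Z,10Z)-5-acetoxy-3,4-dihydroxy-10-methyl-2-methylidene-6-({[(2R)-2-methylbutanoyl]oxy}methyl)-12-[(triethylsilyl)oxy]dodeca-6,10-dienoate | CC[Si](CC)(CC)OC/C=C(/C)CC/C=C(/COC(=O)[C@H](C)CC)[C@@H](OC(C)=O)[C@@H](O)C(O)C(=C)C(=O)OC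
F4 | step 9 | methyl (2Z,4S,5R,6Z,10Z)-5-acetoxy-2-(bromomethyl)-4-hydroxy-10-methyl-6-({[(2R)-2-methylbutanoyl]oxy}methyl)-12-[(triethylsilyl)oxy]dodeca-2,6,10-trienoate | CC[Si](CC)(CC)OC/C=C(/C)CC/C=C(/COC(=O)[C@H](C)CC)[C@@H](OC(C)=O)[C@@H](O)/C=C(\CBr)C(=O)OC
F5 | step 9 | methyl (2Z,4S,5R,6Z,10Z)-5-acetoxy-2-(bromomethyl)-4,12-dihydroxy-10-methyl-6-({[(2R)-2-methylbutanoyl]oxy}methyl)dodeca-2,6,10-trienoate | OC/C=C(/C)CC/C=C(/COC(=O)[C@H](C)CC)[C@@H](OC(C)=O)[C@@H](O)/C=C(\CBr)C(=O)OC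
F6 | step 10 | (4S)-2,2-dimethyl-1,3-dioxolane-4-carbaldehyde, (S)-glyceraldehyde acetonide (bought) | CC1(C)OC[C@@H](C=O)O1
F7 | step 10 | (2Z,6Z)-2-{(R)-[(4S)-2,2-dimethyl-1,3-dioxolan-4-yl](hydroxy)methyl}-6-methyl-8-[(triethylsilyl)oxy]octa-2,6-dien-1-yl (2R)-2-methylbutanoate | CC[Si](CC)(CC)OC/C=C(/C)CC/C=C(/COC(=O)[C@H](C)CC)[C@@H](O)[C@@H]1COC(C)(C)O1
F8 | step 10 | (2Z,6Z)-2-{(R)-acetoxy[(4S)-2,2-dimethyl-1,3-dioxolan-4-yl]methyl}-6-methyl-8-[(triethylsilyl)oxy]octa-2,6-dien-1-yl (2R)-2-methylbutanoate | CC[Si](CC)(CC)OC/C=C(/C)CC/C=C(/COC(=O)[C@H](C)CC)[C@@H](OC(C)=O)[C@@H]1COC(C)(C)O1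
F9 | step 10 | (2Z,6Z)-2-[(1R,2S)-1-acetoxy-2,3-dihydroxypropyl]-8-hydroxy-6-methylocta-2,6-dien-1-yl (2R)-2-methylbutanoate | OC/C=C(/C)CC/C=C(/COC(=O)[C@H](C)CC)[C@@H](OC(C)=O)[C@@H](O)CO
F10 | step 10 | (2Z,6Z)-2-{(1R,2S)-1-acetoxy-2,3-bis[(triethylsilyl)oxy]propyl}-6-methyl-8-[(triethylsilyl)oxy]octa-2,6-dien-1-yl (2R)-2-methylbutanoate | CC[Si](CC)(CC)OC/C=C(/C)CC/C=C(/COC(=O)[C@H](C)CC)[C@@H](OC(C)=O)[C@@H](O[Si](CC)(CC)CC)CO[Si](CC)(CC)CC
F11 | step 10 | (2Z,6Z)-2-{(1R,2R)-1-acetoxy-3-oxo-2-[(triethylsilyl)oxy]propyl}-6-methyl-8-oxoocta-2,6-dien-1-yl (2R)-2-methylbutanoate | O=C/C=C(/C)CC/C=C(/COC(=O)[C@H](C)CC)[C@@H](OC(C)=O)[C@@H](O[Si](CC)(CC)CC)C=O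
F12 | step 10 | methyl (3RS,4S,5R,6Z,10Z)-5-acetoxy-3-hydroxy-10-methyl-2-methylidene-6-({[(2R)-2-methylbutanoyl]oxy}methyl)-12-oxo-4-[(triethylsilyl)oxy]dodeca-6,10-dienoate | O=C/C=C(/C)CC/C=C(/COC(=O)[C@H](C)CC)[C@@H](OC(C)=O)[C@@H](O[Si](CC)(CC)CC)C(O)C(=C)C(=O)OC
F13 | step 12 | methyl (2Z,4S,5R,6Z,10Z)-5-acetoxy-2-(bromomethyl)-4-(methoxymethoxy)-10-methyl-6-({[(2R)-2-methylbutanoyl]oxy}methyl)-12-oxododeca-2,6,10-trienoate | O=C/C=C(/C)CC/C=C(/COC(=O)[C@H](C)CC)[C@@H](OC(C)=O)[C@@H](OCOC)/C=C(\CBr)C(=O)OC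
F14 | step 12 | [(3aS,4S,5R,6Z,10Z,11aR)-5-acetoxy-4-(methoxymethoxy)-10-methyl-3-methylidene-2-oxo-2,3,3a,4,5,8,9,11a-octahydrocyclodeca[b]furan-6-yl]methyl (2R)-2-methylbutanoate (same spatial arrangement as 19) | C=C1C(=O)O[C@@H]2/C=C(/C)CC/C=C(/COC(=O)[C@H](C)CC)[C@@H](OC(C)=O)[C@@H](OCOC)[C@@H]12
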